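A direct plan would make the diaryl ether first, by SNAr of a 4-O-benzyl-3-hydroxybenzaldehyde acetal on 4-fluorobenzaldehyde (acetal aldehyde A1).
It would then condense the two formyl groups in turn with two O-benzyl-2-hydroxyacetophenones, one of them chlorinated, to give bis-chalcone A2.
Both enones would be turned into chromones by Tl(NO3)3 oxidative 1,2-aryl shift and acid cyclisation (tri-O-benzyl bis-isoflavone A3), followed by debenzylation.
The weakest step would be the double oxidative aryl migration: two rearrangements on one molecule, a weakly donating 4-aryloxyphenyl migrating group, aurone and flavone side paths, and stoichiometric trivalent thallium.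
The two Claisen–Schmidt condensations in strong alkali would be slow, and the second would expose an existing enone to Michael and retro-aldol reactions.
The acetal masking and unmasking and the phenol acetylation would add steps without adding skeleton.

The route would rest on the C3–C1′ and C3″–C1‴ bonds. In both B rings the chromone-bearing carbon stands para to an oxygen (C1′/O4′, C1‴/O4‴), so each ring can be carried as an aniline: a nitro group at C1‴ first activates the SNAr that forms the O–C4‴ ether and then, as a diazonium group, leaves from the very carbon that must bond to C3″. Photoredox arylation of an o-hydroxyaryl enaminone by the diazonium salt would join these two innately nucleophilic carbons through an aryl radical and close pyranone ring C (O1–C2) in the same operation. No chalcone, aryl migration, thallium or aldehyde masking would be needed, and the chlorinated and chlorine-free halves would enter separately.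

Key step: step 9

Remark: unprimed and singly primed locants refer to the chlorine-free isoflavone (chromone and ring B), doubly and triply primed locants to the 8-chloro isoflavone. The two arenediazonium tetrafluoroborates are assumed to be isolable solids that are used at once.

Step 1
Reactants: 1 1-(2-hydroxy-4-methoxyphenyl)ethan-1-one (paeonol)
Product: 2 (E)-3-(dimethylamino)-1-(2-hydroxy-4-methoxyphenyl)prop-2-en-1-one
Conditions: Me2NCH(OMe)2 (2 equiv), toluene, 100 °C, 6 h
Reagents that add atoms: N,N-dimethylformamide dimethyl acetal, COC(OC)N(C)C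
Why: Aminomethylenation of the methyl ketone by the formamide acetal (enaminone condensation) should leave the chelated 2-OH free and give the hydrogen-bonded E-enaminone as the thermodynamic isomer.

Step 2
Reactants: 3 5-amino-2-methoxyphenol; 4 1-fluoro-4-nitrobenzene
Product: 5 4-methoxy-3-(4-nitrophenoxy)aniline
Conditions: K2CO3 (1.5 equiv), DMSO, 80 °C, 6 h, N2
Reagents that add atoms: none
Why: SNAr (addition–elimination) at the C–F bond activated by the para-nitro group, in which the phenoxide formed by K2CO3 is far more nucleophilic than the neutral aniline nitrogen, so that O-arylation should be chemoselective.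

Step 3
Reactants: 5 4-methoxy-3-(4-nitrophenoxy)aniline
Product: 6 4-methoxy-3-(4-nitrophenoxy)benzenediazonium tetrafluoroborate
Conditions: t-BuONO (1.2 equiv), HBF4 (48% aq, 2 equiv), EtOH, 0 °C, 1 h; Et2O precipitation
Reagents that add atoms: tert-butyl nitrite, CC(C)(C)ON=O; tetrafluoroboric acid, [H+].F[B-](F)(F)F
Why: Diazotisation of the primary arylamine by an alkyl nitrite in HBF4 should give the sparingly soluble diazonium tetrafluoroborate, while the nitro group and the ethers are inert.

Step 4
Reactants: 6 4-methoxy-3-(4-nitrophenoxy)benzenediazonium tetrafluoroborate; 2 (E)-3-(dimethylamino)-1-(2-hydroxy-4-methoxyphenyl)prop-2-en-1-one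
Product: 8 7-methoxy-3-[4-methoxy-3-(4-nitrophenoxy)phenyl]-4H-chromen-4-one, via 2-(dimethylamino)chromanone aminal 7 (not isolated)
Conditions: 2 (1.5 equiv), eosin Y disodium salt C20H6Br4Na2O5 (2 mol%), DMSO, green LEDs (530 nm), 25 °C, N2, 8 h
Reagents that add atoms: none
Why: Photoredox Meerwein-type arylation–annulation of an o-hydroxyaryl enaminone, in which the aryl radical from 6 adds to the enaminone α-carbon, the α-amino radical is oxidised to the iminium ion, the phenol closes ring C (6-exo-trig) and Me2NH is eliminated, with the nitro group as a spectator and the two sp3 centres of 7 erased.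

Step 5
Reactants: 8 7-methoxy-3-[4-methoxy-3-(4-nitrophenoxy)phenyl]-4H-chromen-4-one
Product: 9 3-[3-(4-aminophenoxy)-4-methoxyphenyl]-7-methoxy-4H-chromen-4-one
Conditions: Fe powder (5 equiv), AcOH–EtOH–H2O 2:2:1, 70 °C, 2 h; filtration through Celite
Reagents that add atoms: none
Why: Béchamp-type dissolving-metal reduction should take the nitro group to the amine without touching the chromone C2=C3 bond, the carbonyl or the diaryl ether.

Step 6
Reactants: 9 3-[3-(4-aminophenoxy)-4-methoxyphenyl]-7-methoxy-4H-chromen-4-one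
Product: 10 4-[2-methoxy-5-(7-methoxy-4-oxo-4H-chromen-3-yl)phenoxy]benzenediazonium tetrafluoroborate
Conditions: t-BuONO (1.2 equiv), HBF4 (48% aq, 2 equiv), MeCN–EtOH 1:1, 0 °C, 1 h; Et2O precipitation
Reagents that add atoms: tert-butyl nitrite, CC(C)(C)ON=O; tetrafluoroboric acid, [H+].F[B-](F)(F)F
Why: Diazotisation of the arylamine as in step 3, the chromone being only weakly basic and stable to cold dilute acid.

Step 7
Reactants: 11 2-chloro-1,3-dimethoxybenzene
Product: 13 1-(3-chloro-2-hydroxy-4-methoxyphenyl)ethan-1-one, via dimethoxy ketone 12 (not isolated)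
Conditions: AcCl (1.2 equiv), AlCl3 (2.5 equiv), CH2Cl2, 0 °C → reflux, 6 h; ice/1 M HCl
Reagents that add atoms: acetyl chloride, CC(=O)Cl
Why: Friedel–Crafts acylation at C4, the only position ortho to one methoxy group and para to the other, followed by chelation-controlled AlCl3 cleavage of the methoxy group that lies between the new ketone and the chlorine.

Step 8
Reactants: 13 1-(3-chloro-2-hydroxy-4-methoxyphenyl)ethan-1-one
Product: 14 (E)-1-(3-chloro-2-hydroxy-4-methoxyphenyl)-3-(dimethylamino)prop-2-en-1-one
Conditions: Me2NCH(OMe)2 (2 equiv), toluene, 100 °C, 6 h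
Reagents that add atoms: N,N-dimethylformamide dimethyl acetal, COC(OC)N(C)C
Why: Enaminone condensation as in step 1, the chelated 2-OH again remaining free and the E-isomer being thermodynamically preferred.

Step 9
Reactants: 10 4-[2-methoxy-5-(7-methoxy-4-oxo-4H-chromen-3-yl)phenoxy]benzenediazonium tetrafluoroborate; 14 (E)-1-(3-chloro-2-hydroxy-4-methoxyphenyl)-3-(dimethylamino)prop-2-en-1-one
Product: 16 8-chloro-7-methoxy-3-{4-[2-methoxy-5-(7-methoxy-4-oxo-4H-chromen-3-yl)phenoxy]phenyl}-4H-chromen-4-one (tri-O-methylbisoflavolin K), via 2-(dimethylamino)chromanone aminal 15 (not isolated)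
Conditions: 14 (2 equiv), eosin Y disodium salt C20H6Br4Na2O5 (2 mol%), DMSO, green LEDs (530 nm), 25 °C, N2, 8 h
Reagents that add atoms: none
Why: Photoexcited eosin Y should reduce 10 by single-electron transfer, loss of N2 giving the aryl radical at C1‴, which adds to the nucleophilic α-carbon of 14; the resulting α-amino radical is oxidised (by the eosin Y radical cation or by 10 in a chain) to an iminium ion. The chelated phenol oxygen then adds to the iminium carbon and closes pyranone ring C of the chlorinated unit in a 6-exo-trig mode (aminal 15), and E1cB loss of Me2NH gives the chromone. The closest known reaction type is the Meerwein-type photoredox arylation of enaminones, run as a domino C–H functionalisation–chromone annulation of o-hydroxyaryl enaminones. No stereocentre has to be controlled, since both sp3 centres of 15 are erased in the elimination. The step needs radical C-arylation at the enaminone α-carbon rather than polar azo coupling, addition to the chromone already present, ring closure onto the neighbouring aryl ring or reaction at C–Cl; the para-aryloxy donor makes 10 a weak azo-coupling electrophile, the captodative enaminone C=C (in excess) is the best radical acceptor in the flask, the radical carbon is para to the ether oxygen so that no Pschorr-type closure is possible, and the aryl chloride is not reduced at the potential of excited eosin Y.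

Step 10
Reactants: 16 8-chloro-7-methoxy-3-{4-[2-methoxy-5-(7-methoxy-4-oxo-4H-chromen-3-yl)phenoxy]phenyl}-4H-chromen-4-one
Product: 17 bisoflavolin K, 8-chloro-7-hydroxy-3-{4-[2-hydroxy-5-(7-hydroxy-4-oxo-4H-chromen-3-yl)phenoxy]phenyl}-4H-chromen-4-one
Conditions: BBr3 (1 M in CH2Cl2, 10 equiv), CH2Cl2, −78 °C → rt, 16 h; MeOH, then H2O
Reagents that add atoms: none
Why: Lewis-acid ether cleavage (BBr3 demethylation) in which bromide attacks the O-methyl carbon of each aryloxyborane complex, whereas the diaryl ether and the aryl chloride offer no sp3 carbon and should persist.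

Compound list
1 | 1-(2-hydroxy-4-methoxyphenyl)ethan-1-one (paeonol) | CC(=O)c1ccc(OC)cc1O | starting material
2 | (E)-3-(dimethylamino)-1-(2-hydroxy-4-methoxyphenyl)prop-2-en-1-one | CN(C)/C=C/C(=O)c1ccc(OC)cc1O | intermediate
3 | 5-amino-2-methoxyphenol | COc1ccc(N)cc1O | starting material
4 | 1-fluoro-4-nitrobenzene | O=[N+]([O-])c1ccc(F)cc1 | starting material
5 | 4-methoxy-3-(4-nitrophenoxy)aniline | COc1ccc(N)cc1Oc1ccc([N+](=O)[O-])cc1 | intermediate
6 | 4-methoxy-3-(4-nitrophenoxy)benzenediazonium tetrafluoroborate | COc1ccc([N+]#N)cc1Oc1ccc([N+](=O)[O-])cc1.F[B-](F)(F)F | intermediate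
7 | 2-(dimethylamino)-7-methoxy-3-[4-methoxy-3-(4-nitrophenoxy)phenyl]chroman-4-one (diastereomer mixture, racemic, not isolated) | CN(C)C1Oc2cc(OC)ccc2C(=O)C1c1ccc(OC)c(Oc2ccc([N+](=O)[O-])cc2)c1 | intermediate
8 | 7-methoxy-3-[4-methoxy-3-(4-nitrophenoxy)phenyl]-4H-chromen-4-one | O=c1c(-c2ccc(OC)c(Oc3ccc([N+](=O)[O-])cc3)c2)coc2cc(OC)ccc12 | intermediate
9 | 3-[3-(4-aminophenoxy)-4-methoxyphenyl]-7-methoxy-4H-chromen-4-one | O=c1c(-c2ccc(OC)c(Oc3ccc(N)cc3)c2)coc2cc(OC)ccc12 | intermediate
10 | 4-[2-methoxy-5-(7-methoxy-4-oxo-4H-chromen-3-yl)phenoxy]benzenediazonium tetrafluoroborate | O=c1c(-c2ccc(OC)c(Oc3ccc([N+]#N)cc3)c2)coc2cc(OC)ccc12.F[B-](F)(F)F | intermediate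
11 | 2-chloro-1,3-dimethoxybenzene | COc1cccc(OC)c1Cl | starting material
12 | 1-(3-chloro-2,4-dimethoxyphenyl)ethan-1-one (not isolated) | CC(=O)c1ccc(OC)c(Cl)c1OC | intermediate
13 | 1-(3-chloro-2-hydroxy-4-methoxyphenyl)ethan-1-one | CC(=O)c1ccc(OC)c(Cl)c1O | intermediate
14 | (E)-1-(3-chloro-2-hydroxy-4-methoxyphenyl)-3-(dimethylamino)prop-2-en-1-one | CN(C)/C=C/C(=O)c1ccc(OC)c(Cl)c1O | intermediate
15 | 8-chloro-2-(dimethylamino)-7-methoxy-3-{4-[2-methoxy-5-(7-methoxy-4-oxo-4H-chromen-3-yl)phenoxy]phenyl}chroman-4-one (diastereomer mixture, racemic, not isolated) | CN(C)C1Oc2c(Cl)c(OC)ccc2C(=O)C1c1ccc(Oc2cc(-c3coc4cc(OC)ccc4c3=O)ccc2OC)cc1 | intermediate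
16 | 8-chloro-7-methoxy-3-{4-[2-methoxy-5-(7-methoxy-4-oxo-4H-chromen-3-yl)phenoxy]phenyl}-4H-chromen-4-one (tri-O-methylbisoflavolin K) | O=c1c(-c2ccc(OC)c(Oc3ccc(-c4coc5c(Cl)c(OC)ccc5c4=O)cc3)c2)coc2cc(OC)ccc12 | intermediate
17 | bisoflavolin K | O=c1c(-c2ccc(O)c(Oc3ccc(-c4coc5c(Cl)c(O)ccc5c4=O)cc3)c2)coc2cc(O)ccc12 | target

Total step count: 10. Longest linear sequence: 7 steps (steps 2, 3, 4, 5, 6, 9 and 10, from 5-amino-2-methoxyphenol).

Steps most likely to fail

Step 9. Polar azo coupling of the diazonium ion at the enaminone carbon, or addition of the aryl radical to the chromone of 10, may outrun the arylation–annulation, so that the chain stalls. The fallback sets out from 9 and 14 and comes back at 16. Amine 9 would be converted by Sandmeyer-type borylation (t-BuONO, B2pin2, MeCN, rt) into 7-methoxy-3-{4-methoxy-3-[4-(4,4,5,5-tetramethyl-1,3,2-dioxaborolan-2-yl)phenoxy]phenyl}-4H-chromen-4-one F1. Enaminone 14 would be closed by iodocyclisation (I2, CHCl3, rt) to 8-chloro-3-iodo-7-methoxy-4H-chromen-4-one F2. Suzuki–Miyaura coupling of the two (Pd(PPh3)4, K2CO3, dioxane–H2O, 80 °C), in which zerovalent palladium inserts into C–I and not into C–Cl, should give 16.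

Step 4. The same competition between radical arylation and azo coupling applies, and the nitro group may in addition be photoreduced. The fallback sets out from 2 and 4 and comes back at 8, with the ether made after the chromone. Enaminone 2 would be iodocyclised (I2, CHCl3, rt) to 3-iodo-7-methoxy-4H-chromen-4-one F3. Suzuki–Miyaura coupling with commercial (3-hydroxy-4-methoxyphenyl)boronic acid F4 (Pd(PPh3)4, Na2CO3, dioxane–H2O, 80 °C) should give 3-(3-hydroxy-4-methoxyphenyl)-7-methoxy-4H-chromen-4-one F5. SNAr of its phenoxide on 4 (K2CO3, DMF, 80 °C) should then give 8.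

Step 7. The one-flask acylation–demethylation may stop at the dimethoxy ketone or go on to cleave the second methyl ether. The fallback sets out from 11 and comes back at 13. Directed ortho-lithiation of 11 at C4 (s-BuLi, TMEDA, THF, −78 °C) and quench with N-methoxy-N-methylacetamide would give 12 as an isolated compound. BCl3 (CH2Cl2, −78 → 0 °C) would then cleave only the methoxy group chelated to the ketone to give 13. This fallback would make no compound outside the list (F0).

Further compounds
F1 | step 9 | 7-methoxy-3-{4-methoxy-3-[4-(4,4,5,5-tetramethyl-1,3,2-dioxaborolan-2-yl)phenoxy]phenyl}-4H-chromen-4-one | O=c1c(-c2ccc(OC)c(Oc3ccc(B4OC(C)(C)C(C)(C)O4)cc3)c2)coc2cc(OC)ccc12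
F2 | step 9 | 8-chloro-3-iodo-7-methoxy-4H-chromen-4-one | COc1ccc2c(=O)c(I)coc2c1Cl
F3 | step 4 | 3-iodo-7-methoxy-4H-chromen-4-one | COc1ccc2c(=O)c(I)coc2c1
F4 | step 4 | (3-hydroxy-4-methoxyphenyl)boronic acid | COc1ccc(B(O)O)cc1O
F5 | step 4 | 3-(3-hydroxy-4-methoxyphenyl)-7-methoxy-4H-chromen-4-one | O=c1c(-c2ccc(OC)c(O)c2)coc2cc(OC)ccc12
F0 | step 7 | none | none
A1 | direct plan | 4-[2-(benzyloxy)-5-(1,3-dioxolan-2-yl)phenoxy]benzaldehyde | O=Cc1ccc(Oc2cc(C3OCCO3)ccc2OCc2ccccc2)cc1
A2 | direct plan | (E,E)-bis-chalcone, (E)-1-[4-(benzyloxy)-2-hydroxyphenyl]-3-[4-(benzyloxy)-3-(4-{(E)-3-[4-(benzyloxy)-3-chloro-2-hydroxyphenyl]-3-oxoprop-1-en-1-yl}phenoxy)phenyl]prop-2-en-1-one | O=C(/C=C/c1ccc(OCc2ccccc2)c(Oc2ccc(/C=C/C(=O)c3ccc(OCc4ccccc4)c(Cl)c3O)cc2)c1)c1ccc(OCc2ccccc2)cc1O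
A3 | direct plan | 7-(benzyloxy)-3-[4-(benzyloxy)-3-{4-[7-(benzyloxy)-8-chloro-4-oxo-4H-chromen-3-yl]phenoxy}phenyl]-4H-chromen-4-one | O=c1c(-c2ccc(OCc3ccccc3)c(Oc3ccc(-c4coc5c(Cl)c(OCc6ccccc6)ccc5c4=O)cc3)c2)coc2cc(OCc3ccccc3)ccc12
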